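**Retrosynthetic overview**

1. End game: the butenolide comes from a 3-furyl ring (singlet oxygen, then NaBH4), C1–OH from a C1–B(pin) bond with retention, the C6 acetate and C7 isobutyrate are placed one at a time, C4=C18 comes from a C4 ketone, and the 7β,8β-diol from OsO4 on a Δ7 alkene.
2. The decalin comes from a 2-thiabicyclo[2.2.2]octene by Raney nickel extrusion of sulfur, which frees the angular C19 methyl and the C2 methylene.
3. The thiabicycle comes from an intramolecular Diels–Alder reaction that forms C1–C2 and C5–C10 and closes rings A and B together. Enabling feature: in ring A (C1, C2, C3, C4, C5, C10) the edge C2–C3–C4–C5 can be a diene (C4 as silyl enol ether) and the edge C10–C1 an (E)-alkenylboronate (C1–O as C1–B); the angular C19 methyl on C5 is cis to C2 and is tied to it through sulfur as a 2H-thiopyran, which locks the diene s-cis.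
4. The cycloaddition precursor comes from an aldol union of a thiopyranone silyl dienol ether with a (Z)-enal; the (Z)-C7=C8 alkene from a temporary α,β-unsaturated δ-lactone (intramolecular HWE); C9 and C11 from one iridium-catalysed tert-(hydroxy)prenylation of 2-(furan-3-yl)ethanol with isoprene monoxide.
5. Ring order: temporary δ-lactone (opened again), then rings A and B in one step (with the temporary thia-bridge), then the butenolide last.

Key step: step 14

Remarks: Clerodane numbering (C1–C20) is used for all locants; α/β refer to the usual drawing with H-10 β. Assumptions: 2-(furan-3-yl)ethanol is taken as commercial; the catalyst antipodes named in steps 3 and 12 are assumed to give the required sense of induction (otherwise the enantiomeric catalyst is used); the tert-(hydroxy)prenylation is assumed to give the anti diol (secondary OH anti to CH2OH in the zigzag through the vinyl group).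

**Route**

Step 1
Reactants: 1 tetrahydro-4H-thiopyran-4-one
Product: 2 2,3-dihydro-4H-thiopyran-4-one
Conditions: NCS, pyridine, CH2Cl2, 0 °C to rt
Reagents that add atoms: none
Why: α-Chlorination of the sulfide followed by pyridine-induced loss of HCl (Pummerer-type dehydrogenation) should give the vinylogous thioester, with no stereocentre involved.

Step 2
Reactants: 2 2,3-dihydro-4H-thiopyran-4-one
Product: 3 4-(trimethylsilyloxy)-2H-thiopyran
Conditions: LDA, THF, −78 °C; TMSCl; used crude
Reagents that add atoms: chlorotrimethylsilane, C[Si](C)(C)Cl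
Why: Kinetic deprotonation at the only enolisable position and O-silylation (silyl enol ether formation) should give the cross-conjugated silyl dienol ether.

Step 3
Reactants: 4 2-(furan-3-yl)ethanol; 5 2-methyl-2-vinyloxirane (isoprene monoxide, racemic)
Product: 6 (2S,3S)-2-ethenyl-4-(furan-3-yl)-2-methylbutane-1,3-diol
Conditions: Ir(η3-allyl)[(R)-Tol-BINAP](4-cyano-3-nitrobenzoate-C,O) (5 mol %), K3PO4 (5 mol %), THF, 45 °C
Reagents that add atoms: none
Why: Iridium-catalysed redox-neutral carbonyl tert-(hydroxy)prenylation (transfer-hydrogenative allylation) should add the (E)-σ-allyliridium species from the vinyl epoxide to the aldehyde formed in situ through a chair transition state, which sets the C9 quaternary centre and the C11 carbinol anti, with the absolute sense fixed by the ligand.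

Step 4
Reactants: 6 (2S,3S)-2-ethenyl-4-(furan-3-yl)-2-methylbutane-1,3-diol
Product: 7 primary (C10–O) 2-(diethoxyphosphoryl)acetate of 6
Conditions: (EtO)2P(O)CH2CO2H, DCC, DMAP (cat.), CH2Cl2, 0 °C
Reagents that add atoms: 2-(diethoxyphosphoryl)acetic acid, OC(=O)CP(=O)(OCC)OCC
Why: Steglich esterification should acylate the primary hydroxyl selectively over the neopentylic secondary one and brings in C6 and C7.

Step 5
Reactants: 7 primary phosphonoacetate
Product: 8 11-O-isobutyrate of 7
Conditions: (i-PrCO)2O, DMAP, Et3N, CH2Cl2, rt to 40 °C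
Reagents that add atoms: isobutyric anhydride, CC(C)C(=O)OC(=O)C(C)C
Why: DMAP-catalysed acylation installs the final C11 isobutyrate early, where it also blocks lactonisation through O-11, and does not touch the stereocentre.

Step 6
Reactants: 8 vinyl phosphonoacetate isobutyrate
Product: 9 methyl ketone (vinyl group oxidised to acetyl, C8=O with C17 methyl)
Conditions: PdCl2 (10 mol %), CuCl (1 equiv), O2 (1 atm), DMF/H2O 7:1, rt
Reagents that add atoms: water, O
Why: Tsuji–Wacker oxidation (Markovnikov oxypalladation of the terminal vinyl group) should give the methyl ketone.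

Step 7
Reactants: 9 methyl ketone
Product: 10 (5S)-4,5-dimethyl-5-[(1S)-2-(furan-3-yl)-1-(2-methylpropanoyloxy)ethyl]-5,6-dihydro-2H-pyran-2-one
Conditions: LiCl, DBU, MeCN, rt
Reagents that add atoms: none
Why: Intramolecular Horner–Wadsworth–Emmons olefination under Masamune–Roush conditions closes the six-membered lactone and thereby fixes the C7=C8 geometry as Z (C6 cis to C9), which an acyclic olefination would not give.

Step 8
Reactants: 10 unsaturated δ-lactone
Product: 11 (Z)-N-methoxy-N-methyl enamide with free C10 hydroxyl (ring-opened 10)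
Conditions: MeNH(OMe)·HCl, Me3Al, CH2Cl2, 0 °C to rt
Reagents that add atoms: N,O-dimethylhydroxylamine hydrochloride, CNOC.Cl
Why: Weinreb aminolysis of the lactone by the aluminium amide opens the ring with retention of the Z alkene and frees the C10 hydroxyl, while the hindered C11 isobutyrate should react much more slowly.

Step 9
Reactants: 11 hydroxy Weinreb amide
Product: 12 C10 aldehyde of the (Z)-Weinreb amide
Conditions: Dess–Martin periodinane, NaHCO3, CH2Cl2, 0 °C to rt
Reagents that add atoms: none
Why: Dess–Martin oxidation gives the non-enolisable neopentylic aldehyde before the hydroxy amide can relactonise.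

Step 10
Reactants: 12 aldehyde
Product: 13 (Z)-Weinreb amide bearing the (E)-2-(pinacolboryl)ethenyl group on C9
Conditions: CrCl2, Cl2CHB(pin), LiI, THF, rt
Reagents that add atoms: 2-(dichloromethyl)-4,4,5,5-tetramethyl-1,3,2-dioxaborolane, ClC(Cl)B1OC(C)(C)C(C)(C)O1
Why: Takai–Utimoto boryl-olefination with the geminal dichromium reagent should give the (E)-alkenylboronate, which is both the dienophile and the masked C1 oxygen.

Step 11
Reactants: 13 Weinreb amide alkenylboronate
Product: 14 (Z)-enal (C6 aldehyde) bearing the (E)-alkenylboronate and the 11S isobutyrate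
Conditions: DIBAL-H (1.2 equiv), CH2Cl2, −78 °C; Rochelle salt work-up; used at once
Reagents that add atoms: none
Why: DIBAL-H reduction of the Weinreb amide through its chelated tetrahedral intermediate gives the (Z)-enal at −78 °C, the hindered isobutyrate and the boronate being slower to react.

Step 12
Reactants: 3 4-(trimethylsilyloxy)-2H-thiopyran; 14 (Z)-enal
Product: 15 anti aldol adduct (3-substituted 2,3-dihydro-4H-thiopyran-4-one with the C6 carbinol configured for the later 6α-oxygen)
Conditions: SiCl4 (1.5 equiv), (R,R)-bisphosphoramide catalyst [pentane-1,5-diylbis(methylamino)-linked bis-phosphoramide of (R)-N,N′-dimethyl-1,1′-binaphthyl-2,2′-diamine] (5 mol %), i-Pr2NEt (10 mol %), CH2Cl2, −78 °C; then aq. KF/NaHCO3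
Reagents that add atoms: none
Why: Lewis-base-catalysed, SiCl4-mediated Mukaiyama aldol addition of the (E)-configured cyclic enol ether should give the anti aldol, the chiral phosphoramide-bound silicon cation fixing the aldehyde face and so C6 (C5 is erased again in step 13).

Step 13
Reactants: 15 aldol adduct
Product: 16 bis(triethylsilyl) compound: 4-(triethylsilyloxy)-2H-thiopyran-3-yl carbinol triethylsilyl ether
Conditions: TESOTf (2.5 equiv), Et3N, CH2Cl2, −78 to 0 °C
Reagents that add atoms: triethylsilyl trifluoromethanesulfonate, CC[Si](CC)(CC)OS(=O)(=O)C(F)(F)F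
Why: O-Silylation of the C6 hydroxyl and soft enolisation (silyl triflate and amine) toward C5, the only enolisable position, should give the 4-silyloxy-2H-thiopyran diene.

Step 14
Reactants: 16 bis(triethylsilyl) diene boronate
Product: 18 thiabicyclic C4 ketone (2-thiabicyclo[2.2.2]octan-5-one fused to ring B; C1 B(pin) β; C6 OSiEt3 α), via silyl enol ether cycloadduct 17 (not isolated)
Conditions: toluene (5 mM), BHT, base-washed sealed tube, 135 °C; then K2CO3 (cat.), MeOH/THF, 0 °C
Reagents that add atoms: none
Why: Thermal, concerted, normal-electron-demand intramolecular Diels–Alder reaction: the s-cis-locked, electron-rich diene C2=C3–C4(OSiEt3)=C5 of the 2H-thiopyran adds suprafacially to the (E)-alkenylboronate C10=C1, forming C5–C10 and C1–C2 at once, and methanolysis of the silyl enol ether then gives the C4 ketone. The closest known reaction types are intramolecular Diels–Alder reactions of 2H-thiopyrans used as cis-diene surrogates and cycloadditions of alkenylboronates. Ring A closes by the [4+2] event itself (as the carbocyclic six-membered ring of a 2-thiabicyclo[2.2.2]octene) and ring B closes as the six-membered ring defined by the four-atom tether C6–C9 (mode of a 1,7,9-decatriene cyclisation with the tether on the diene terminus). C1 and C10 follow from the (E)-alkene geometry (boron cis to H-10), the trans fusion at C5/C10 from the transition state with the tether exo and boron endo, C2 from the bicyclic frame, and the absolute sense from C9, which places its large C11 branch pseudo-equatorial and its methyl pseudo-axial beside the CH2–S bridge, reinforced by the pseudo-equatorial C6 silyl ether. The step needs exo-tether over endo-tether selectivity and one diene face; the (Z)-C7=C8 alkene pre-organises the tether, the tether length enforces the regiochemistry, and the sulfur bridge removes the inside-methyl penalty that would block an acyclic 5-methyl diene.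

Step 15
Reactants: 18 thiabicyclic ketone
Product: 19 trans-decalin-4-one (1β-B(pin), 5α-methyl, 6α-OSiEt3, Δ7, 9α-methyl, 10β-H, 11S isobutyrate, 12-(furan-3-yl))
Conditions: Raney nickel (Ni, W-2 grade, excess), acetone/EtOH, rt
Reagents that add atoms: none
Why: Raney nickel hydrogenolysis of both C–S bonds (desulfurisation) extrudes sulfur and unveils the C19 angular methyl and the C2 methylene, while the hindered trisubstituted alkene, the furan and the C–B bond should survive in the acetone-deactivated medium.

Step 16
Reactants: 19 decalone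
Product: 20 7β,8β-diol
Conditions: OsO4 (1.1 equiv), pyridine, THF, 0 °C to rt; then aq. NaHSO3
Reagents that add atoms: osmium tetroxide, O=[Os](=O)(=O)=O
Why: Osmylation should occur from the β face, opposite the axial C19 and C20 methyls and anti to the allylic C6 silyl ether, and so sets C7 and C8 as the cis 7β,8β-diol.

Step 17
Reactants: 20 diol
Product: 21 7β-isobutyrate (8β-OH free)
Conditions: i-PrCOCl, pyridine, DMAP, CH2Cl2, 0 °C to rt
Reagents that add atoms: isobutyryl chloride, CC(C)C(=O)Cl
Why: DMAP-catalysed acylation takes the secondary C7 hydroxyl and leaves the tertiary C8 hydroxyl free.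

Step 18
Reactants: 21 C4 ketone
Product: 22 4(18)-methylene compound
Conditions: Zn, CH2Br2, TiCl4, THF/CH2Cl2, 0 °C to rt
Reagents that add atoms: dibromomethane, BrCBr
Why: Takai–Lombardo methylenation is non-basic and selective for the hindered ketone in the presence of esters, so the exocyclic C4=C18 alkene should form without acyl migration.

Step 19
Reactants: 22 C6 triethylsilyl ether
Product: 23 6α-alcohol
Conditions: PPTS (cat.), MeOH/CH2Cl2, rt
Reagents that add atoms: none
Why: Acid-catalysed methanolysis of the triethylsilyl ether frees only the C6 hydroxyl, and the mildly acidic medium suppresses migration of the C7 isobutyrate.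

Step 20
Reactants: 23 6α-alcohol
Product: 24 6α-acetate
Conditions: Ac2O, pyridine, DMAP (cat.), CH2Cl2, rt
Reagents that add atoms: acetic anhydride, CC(=O)OC(C)=O
Why: DMAP-catalysed acetylation reaches only the C6 hydroxyl, because C1 is still masked as the boronate and the C8 hydroxyl is tertiary.

Step 21
Reactants: 24 C1 boronate
Product: 25 1β-alcohol (furan still in place)
Conditions: NaBO3·4H2O, THF/pH 7 phosphate buffer, 0 °C to rt
Reagents that add atoms: sodium perborate, [Na+].[O-]OB=O
Why: Peroxoborate oxidation of the C–B bond (1,2-migration from boron to oxygen) proceeds with retention and should give the equatorial 1β-hydroxyl.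

Step 22
Reactants: 25 furan
Product: 27 target compound CNP0325163.1, via γ-hydroxybutenolide 26 (not isolated)
Conditions: O2, visible light, rose bengal (cat.), i-Pr2NEt, CH2Cl2, −78 °C; then NaBH4, EtOH, 0 °C; aq. HCl work-up
Reagents that add atoms: dioxygen, O=O
Why: [4+2] Addition of singlet oxygen to the 3-substituted furan and amine-induced Kornblum–DeLaMare-type fragmentation of the endoperoxide should give the β-substituted γ-hydroxybutenolide regioselectively, and NaBH4 reduction of its open aldehyde form with relactonisation gives the butenolide.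

**Compound list**

1 | tetrahydro-4H-thiopyran-4-one | O=C1CCSCC1 | starting material
2 | 2,3-dihydro-4H-thiopyran-4-one | O=C1C=CSCC1 | intermediate
3 | 4-(trimethylsilyloxy)-2H-thiopyran | C[Si](C)(C)OC1=CCSC=C1 | intermediate
4 | 2-(furan-3-yl)ethanol | OCCc1ccoc1 | starting material
5 | 2-methyl-2-vinyloxirane (isoprene monoxide, racemic) | CC1(C=C)CO1 | starting material
6 | (2S,3S)-2-ethenyl-4-(furan-3-yl)-2-methylbutane-1,3-diol (CH2OH = C10, vinyl = C8/C17, carbinol = C11) | OC[C@](C)(C=C)[C@@H](O)Cc1ccoc1 | intermediate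
7 | primary (C10–O) 2-(diethoxyphosphoryl)acetate of 6 | CCOP(=O)(OCC)CC(=O)OC[C@](C)(C=C)[C@@H](O)Cc1ccoc1 | intermediate
8 | 11S-isobutyrate of 7 | CCOP(=O)(OCC)CC(=O)OC[C@](C)(C=C)[C@@H](OC(=O)C(C)C)Cc1ccoc1 | intermediate
9 | methyl ketone (acetyl on C9 in place of vinyl) | CCOP(=O)(OCC)CC(=O)OC[C@](C)(C(C)=O)[C@@H](OC(=O)C(C)C)Cc1ccoc1 | intermediate
10 | (5S)-4,5-dimethyl-5-[(1S)-2-(furan-3-yl)-1-(2-methylpropanoyloxy)ethyl]-5,6-dihydro-2H-pyran-2-one | O=C1C=C(C)[C@@](C)(CO1)[C@@H](OC(=O)C(C)C)Cc1ccoc1 | intermediate
11 | (Z)-N-methoxy-N-methyl enamide with C10 hydroxymethyl (C9, C11 as in 10) | CON(C)C(=O)/C=C(C)\[C@@](C)(CO)[C@@H](OC(=O)C(C)C)Cc1ccoc1 | intermediate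
12 | (Z)-N-methoxy-N-methyl enamide with C10 formyl | CON(C)C(=O)/C=C(C)\[C@@](C)(C=O)[C@@H](OC(=O)C(C)C)Cc1ccoc1 | intermediate
13 | (Z)-N-methoxy-N-methyl enamide with (E)-2-(pinacolboryl)ethenyl on C9 | CON(C)C(=O)/C=C(C)\[C@@](C)(/C=C/B1OC(C)(C)C(C)(C)O1)[C@@H](OC(=O)C(C)C)Cc1ccoc1 | intermediate
14 | (Z)-enal with (E)-alkenylboronate and 11S isobutyrate | O=C/C=C(C)\[C@@](C)(/C=C/B1OC(C)(C)C(C)(C)O1)[C@@H](OC(=O)C(C)C)Cc1ccoc1 | intermediate
15 | anti aldol adduct: 3-substituted 2,3-dihydro-4H-thiopyran-4-one with free C6 hydroxyl | O=C1C=CSC[C@H]1[C@@H](O)/C=C(C)\[C@@](C)(/C=C/B1OC(C)(C)C(C)(C)O1)[C@@H](OC(=O)C(C)C)Cc1ccoc1 | intermediate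
16 | cycloaddition precursor: 4-(triethylsilyloxy)-2H-thiopyran-3-yl carbinol triethylsilyl ether with (Z)-C7=C8 and (E)-alkenylboronate | CC[Si](CC)(CC)OC1=C(CSC=C1)[C@@H](O[Si](CC)(CC)CC)/C=C(C)\[C@@](C)(/C=C/B1OC(C)(C)C(C)(C)O1)[C@@H](OC(=O)C(C)C)Cc1ccoc1 | intermediate
17 | cycloadduct: 2-thiabicyclo[2.2.2]oct-5-ene silyl enol ether fused to ring B (S bridges C2 and C19) | CC[Si](CC)(CC)OC1=C[C@H]3[C@@H](B4OC(C)(C)C(C)(C)O4)[C@H]2[C@@]1(CS3)[C@@H](O[Si](CC)(CC)CC)C=C(C)[C@]2(C)[C@H](Cc1ccoc1)OC(=O)C(C)C | intermediate
18 | thiabicyclic C4 ketone | O=C1C[C@H]3[C@@H](B4OC(C)(C)C(C)(C)O4)[C@H]2[C@@]1(CS3)[C@@H](O[Si](CC)(CC)CC)C=C(C)[C@]2(C)[C@H](Cc1ccoc1)OC(=O)C(C)C | intermediate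
19 | trans-decalin-4-one: 1β-B(pin), 5α-Me, 6α-OSiEt3, Δ7, 9α-Me, 10β-H, 11S-OCOiPr, 12-(furan-3-yl) | O=C1CC[C@@H](B3OC(C)(C)C(C)(C)O3)[C@H]2[C@@]1(C)[C@@H](O[Si](CC)(CC)CC)C=C(C)[C@]2(C)[C@H](Cc1ccoc1)OC(=O)C(C)C | intermediate
20 | 7β,8β-diol of 19 | O=C1CC[C@@H](B3OC(C)(C)C(C)(C)O3)[C@H]2[C@@]1(C)[C@@H](O[Si](CC)(CC)CC)[C@H](O)[C@](C)(O)[C@]2(C)[C@H](Cc1ccoc1)OC(=O)C(C)C | intermediate
21 | 7β-isobutyrate of 20 | O=C1CC[C@@H](B3OC(C)(C)C(C)(C)O3)[C@H]2[C@@]1(C)[C@@H](O[Si](CC)(CC)CC)[C@H](OC(=O)C(C)C)[C@](C)(O)[C@]2(C)[C@H](Cc1ccoc1)OC(=O)C(C)C | intermediate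
22 | 4(18)-methylene compound | C=C1CC[C@@H](B3OC(C)(C)C(C)(C)O3)[C@H]2[C@@]1(C)[C@@H](O[Si](CC)(CC)CC)[C@H](OC(=O)C(C)C)[C@](C)(O)[C@]2(C)[C@H](Cc1ccoc1)OC(=O)C(C)C | intermediate
23 | 6α-alcohol | C=C1CC[C@@H](B3OC(C)(C)C(C)(C)O3)[C@H]2[C@@]1(C)[C@@H](O)[C@H](OC(=O)C(C)C)[C@](C)(O)[C@]2(C)[C@H](Cc1ccoc1)OC(=O)C(C)C | intermediate
24 | 6α-acetate | C=C1CC[C@@H](B3OC(C)(C)C(C)(C)O3)[C@H]2[C@@]1(C)[C@@H](OC(C)=O)[C@H](OC(=O)C(C)C)[C@](C)(O)[C@]2(C)[C@H](Cc1ccoc1)OC(=O)C(C)C | intermediate
25 | 1β-alcohol with 3-furyl side chain | C=C1CC[C@@H](O)[C@H]2[C@@]1(C)[C@@H](OC(C)=O)[C@H](OC(=O)C(C)C)[C@](C)(O)[C@]2(C)[C@H](Cc1ccoc1)OC(=O)C(C)C | intermediate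
26 | γ-hydroxybutenolide (both C16 epimers) | C=C1CC[C@@H](O)[C@H]2[C@@]1(C)[C@@H](OC(C)=O)[C@H](OC(=O)C(C)C)[C@](C)(O)[C@]2(C)[C@H](CC1=CC(=O)OC1O)OC(=O)C(C)C | intermediate
27 | CNP0325163.1: 6α-acetoxy-1β,8β-dihydroxy-7β,11S-bis(2-methylpropanoyloxy)cleroda-4(18),13-dien-15,16-olide | C=C1CC[C@@H](O)[C@H]2[C@@]1(C)[C@@H](OC(C)=O)[C@H](OC(=O)C(C)C)[C@](C)(O)[C@]2(C)[C@H](CC1=CC(=O)OC1)OC(=O)C(C)C | target

**Step count and risks**

Total steps: 22. Longest linear sequence: 20 (steps 3 to 22); the thiopyran branch (steps 1 and 2) joins at step 12.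

Steps most likely to fail:

1. Step 14 (key cycloaddition). The weakly activated alkenylboronate may add too slowly, so that loss of the silyl enol ether or a 1,5-hydrogen shift of the 2H-thiopyran competes, or the tether may fold endo and give the cis-fused adduct. Fallback: setting out from 15, double deprotonation (KHMDS, 2.2 equiv, THF, −78 to 0 °C) would give the alkoxide dienolate. Its 2-oxido-diene should undergo an anion-accelerated intramolecular Diels–Alder (tandem Michael) reaction at low temperature, the C6 alkoxide being unable to eliminate. Protonation would give the 6-hydroxy thiabicyclic ketone F1, and silylation (TESCl, imidazole, DMF) brings the material back to the route at 18.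

2. Step 12 (aldol). Catalyst control of the carbonyl face at C6 may be insufficient with the hindered (Z)-enal, or the enal may isomerise to E under the Lewis acid. Fallback: setting out from 2 and 14, the lithium enolate of 2 (LDA, THF, −78 °C) would add without catalyst control to give 15 together with the anti aldol adduct epimeric at C5 and C6, F2. After chromatographic separation, F2 would be cleaved back to 2 and 14 by retro-aldol (DBU cat., toluene) and resubmitted, so that the material returns to the route at 15.

3. Step 6 (Wacker oxidation). Palladation or oxidation of the furan may compete with the slow oxypalladation of the neopentylic vinyl group. Fallback: setting out from 8, Mukaiyama hydration by hydrogen-atom transfer (Co(acac)2 cat., PhSiH3, O2, i-PrOH, rt) would give the Markovnikov secondary alcohol (both C8 epimers) F3, and Dess–Martin oxidation brings it back to the route at 9.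

**Further compounds**

F1 | step 14 | 6-hydroxy thiabicyclic ketone (18 without the C6 silyl group) | O=C1C[C@H]3[C@@H](B4OC(C)(C)C(C)(C)O4)[C@H]2[C@@]1(CS3)[C@@H](O)C=C(C)[C@]2(C)[C@H](Cc1ccoc1)OC(=O)C(C)C
F2 | step 12 | anti aldol adduct epimeric with 15 at C5 and C6 | O=C1C=CSC[C@@H]1[C@H](O)/C=C(C)\[C@@](C)(/C=C/B1OC(C)(C)C(C)(C)O1)[C@@H](OC(=O)C(C)C)Cc1ccoc1
F3 | step 6 | secondary alcohol at C8 (both epimers) from hydration of 8 | CCOP(=O)(OCC)CC(=O)OC[C@](C)(C(C)O)[C@@H](OC(=O)C(C)C)Cc1ccoc1
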